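## Structural features

The target is one cyclohexane ring, the quinic acid ring. C1 is a tertiary carbinol that also carries the carboxylic acid, C2 and C6 are methylenes, and C3, C4 and C5 are three contiguous oxygenated stereocentres. O3 carries an (E)-caffeoyl ester and is axial and cis to O4. O4 carries an (E)-p-coumaroyl ester and is equatorial. O5 is a free equatorial hydroxyl, trans to O4 and on the ring face of the carboxyl carbon, so the configuration is that of natural (−)-quinic acid. Fragile points are the two cinnamate esters (they migrate between neighbouring hydroxyls under base), the oxidisable catechol, the light-sensitive (E)-alkenes, and the β-oxygen at C1, which is lost easily once a carbonyl sits at C3 or C5. The real difficulty is not the carbocycle but telling four oxygens apart, so that two different acyl groups end up on the adjacent O3 and O4 while O1 and O5 stay free. The key step uses the fact that the chain C3–C2–C1(OH)(CO2H)–C6–C5 is the whole carbon skeleton of citric acid: only C4 must be added, and the ring closes by forming C4–C5.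

## Logic of the disconnections

25 ⇒ 24 ⇒ 23. Four O–Si bonds and then the O1–CH2–O–C7 acetal-lactone are put back. The phenols, O5–H and the hydroxy-acid unit cannot coexist with acylating agents, hydride or oxidant. The gain is that every acidic or nucleophilic site is masked by only two kinds of group. The demand is that the lactone is opened while O5 is still silylated and that the final desilylation stays non-basic, so no ester can move to O5.

23 ⇒ 18 + 21. The acyl C–O bond at O4 is cut. This is the last skeletal C–O bond formed, so the coumaroyl group sees the fewest steps. The gain is a ring fragment with a single free hydroxyl and a simple protected acid. The demand is that acylation of a flanked equatorial alcohol outruns migration of the O3 ester.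

18 ⇒ 17 ⇒ 12 + 15. The benzylic ether on O4 is restored, then the acyl C–O bond at O3 is cut. O3 and O4 need different acyl groups, so they are addressed one at a time, and the ether is orthogonal to silyl ethers and esters. The gain is that 12 has only one free hydroxyl. The demand is a neutral oxidative ether cleavage and acylation of an axial alcohol.

12 ⇒ 11 ⇒ 10. The C3–H bond (alcohol back to ketone) and the O5–Si bond are removed. A C3 ketone is what an aldol closure leaves, and as a ketone O3 is automatically different from O4 and O5. The gain is one stereocentre fewer. The demand is hydride delivery from the equatorial direction to give the axial alcohol.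

10 ⇒ 9. The C4–C5 ring bond is cut. It is flanked by the C3 carbonyl and the C5 hydroxyl (aldol retron), and cutting it removes the ring and two stereocentres. The demand is that the enamine forms toward C4, attacks one face of the C5 aldehyde, and does not expel the β-oxygen at C1.

9 ⇒ 8 ⇒ 6 + 7 ⇒ 4. The C5 aldehyde is traced back to a thioester. The C4–O ether bond is cut to give 6 and 7, and the C3–C4 bond is cut to give 4 and a one-carbon diazo reagent. The gain is that the two arms of 4 differ only as acid versus thioester. The demand is that each operation touches one arm only and that conditions stay neutral.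

4 ⇒ 3 ⇒ 2 ⇒ 1. The C–S bond, the anhydride C–O bond and the two acetal C–O bonds are cut. 3 is achiral with enantiotopic carbonyls, so C1, the one stereocentre carried to the target, comes from a catalytic desymmetrisation. The acetal protects the α-hydroxy acid and prevents the central carboxyl from forming the five-membered anhydride. The gain is a return to achiral 1. The demand is a catalyst that distinguishes carbonyls differing only through O versus C=O at the spiro carbon.

15 ⇒ 13 and 21 ⇒ 19. The phenolic O–Si bonds are cut. The phenols must be masked during acid chloride formation and during the quinone oxidation. The demand is selective loss of the labile silyl ester after persilylation.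

## Other disconnections considered

Alternative 1: The ring is cut at C1–C6 and C2–C3, as a Diels–Alder adduct with its alkene at C4=C5.
- Forward step: 2-(benzoyloxy)acrolein A1 and buta-1,3-diene A2 would combine under a chiral primary ammonium salt (iminium activation) to (S)-1-formylcyclohex-3-en-1-yl benzoate A3, which already has the C1 configuration of the target.
- In favour: two C–C bonds and the quaternary carbinol centre arise in one catalytic step from trivial achiral components. The follow-up is classical: oxidation to the acid, halolactonisation onto C5, elimination to C3=C4, and cis-dihydroxylation away from the lactone bridge, giving 1-O-benzoylquinic acid 1,5-lactone A4. Every further stereocentre is relayed from C1.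
- Against: A2 is a gaseous, weakly reactive diene, and this mode of catalysis is most secure with cyclic dienes, so the enantiocontrol is uncertain. A4 has O3 and O4 free together; two different cinnamoyl groups would have to be placed by reactivity difference alone. The lactone must then be opened without moving the esters.
- Comparison: in step economy (about ten to twelve steps) it is better than the chosen plan. In mechanism the cycloaddition is constitutionally more predictable than an aldol that competes with elimination, so it is equal or better. In structure the chosen plan is stronger, because 10 leaves the key step with O3 as ketone, O4 as ether and O5 as free hydroxyl.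

Alternative 2: The ring is cut at C3=C4 after a retro-dihydroxylation.
- Forward step: the quaternary centre would come from L-malic acid A5 by alkylation with self-regeneration of the stereocentre. The diene methyl (2S,4R)-2,4-dihydroxy-2-(prop-2-en-1-yl)hex-5-enoate A6 would be closed with the second-generation Grubbs catalyst, with loss of ethylene, to methyl (1S,5R)-1,5-dihydroxycyclohex-3-ene-1-carboxylate A7.
- In favour: C1 is bought from the chiral pool, and metathesis of a 1,7-diene to a cyclohexene is among the most dependable ring closures and tolerates free hydroxyls. Dihydroxylation of A7 anti to the allylic C5 hydroxyl would set C3 and C4 together and give methyl (−)-quinate A8.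
- Against: C5 would come from a vinyl addition to a β-oxygenated aldehyde with uncertain 1,3-induction. A8 has three undifferentiated secondary hydroxyls, which is the same problem as starting from the natural acid. A methyl ester is harder to remove beside two cinnamates than an acylal-type lactone.
- Comparison: in mechanism the ring closure is better than the chosen aldol. In step economy it is about equal (roughly eight steps to A8, then seven or eight for differentiation and acylation). In structure the chosen plan is better, since its key product needs no protecting-group shuffling.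

Alternative 3: The ring is cut at C1–C2.
- Forward step: the methyl ketone enolate (future C2) of ethyl 3-[(4R,5S)-5-acetyl-2,2-dimethyl-1,3-dioxolan-4-yl]-2-oxopropanoate A10, made from diethyl D-tartrate A9, would add to the α-keto ester carbonyl (future C1) to give ethyl 4,5-O-isopropylidene-3-dehydroquinate A11.
- In favour: the bond is the one closed in the shikimate pathway. C4 and C5 come with the right trans relationship from the chiral pool, so no asymmetric catalyst and no desymmetrisation are needed; on this point it is better than the chosen plan. The C3 ketone emerges just as in 10, and the acceptor is strongly electrophilic.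
- Against: the donor ketone can also enolise toward C4, which leads to epimerisation or expulsion of O5. The C6 protons of the keto ester are acidic and β to O5. The trans-fused acetonide is strained. C1 would be set only by thermodynamic preference. O4 and O5 leave the key step tied in one acetal, although only O4 is acylated in the target, and selective acylation of O4 over the less hindered O5 is unlikely.
- Comparison: in reaction type (intramolecular aldol to a 3-dehydroquinate) and in step count the two plans are equal. The chosen plan is better in enolisation regiochemistry, because only the wanted oxygenated side can close a six-membered ring, and in oxygen differentiation.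

Key step: step 7

Remark on names: "quinic acid 1,7-methylene dioxolanone" means the (−)-quinic acid skeleton with O1 and the carboxyl carbon C7 bridged by CH2 as a spiro 1,3-dioxolan-4-one. Ring numbering and configuration are those of (−)-quinic acid; in the dioxolanone itself the quaternary carbon is C5 and the carbonyl C4.
Assumption: the quinine-derived catalyst of step 3 is taken to give the (S)-acid 4; if the sense is the opposite, the quinidine-derived pseudoenantiomer is used with no other change.

## Route

Step 1
Reactants: 1 citric acid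
Product: 2 2,2'-(5-oxo-1,3-dioxolane-4,4-diyl)diacetic acid
Conditions: (CH2O)n (1.2 equiv), neat melt, 140 °C; crystallise from H2O
Reagents that add atoms: formaldehyde (as paraformaldehyde), C=O
Why: Acetalisation of the α-hydroxy acid unit (tertiary OH and central CO2H) gives the five-membered 1,3-dioxolan-4-one and leaves both CH2CO2H arms free; the product is achiral.

Step 2
Reactants: 2 2,2'-(5-oxo-1,3-dioxolane-4,4-diyl)diacetic acid
Product: 3 1,3,8-trioxaspiro[4.5]decane-4,7,9-trione
Conditions: Ac2O, 60 °C; evaporate with toluene
Reagents that add atoms: none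
Why: Cyclodehydration of a 3,3-disubstituted glutaric acid; gem-disubstitution favours the six-membered anhydride, and the central carboxyl is tied up, so the unsymmetrical five-membered anhydride cannot form.

Step 3
Reactants: 3 1,3,8-trioxaspiro[4.5]decane-4,7,9-trione
Product: 4 (S)-2-{4-[2-(benzylsulfanyl)-2-oxoethyl]-5-oxo-1,3-dioxolan-4-yl}acetic acid
Conditions: BnSH (1.1 equiv), N-(9-deoxy-epi-quinin-9-yl)-3,5-bis(trifluoromethyl)benzenesulfonamide (10 mol%), MTBE, 0 °C to rt; dilute HCl wash
Reagents that add atoms: phenylmethanethiol, SCc1ccccc1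
Why: Organocatalytic desymmetrising thiolysis of a prochiral glutaric anhydride: the quinuclidine activates the thiol as a general base while the sulfonamide N–H binds one of the two enantiotopic carbonyls. This sets the stereocentre that becomes C1, and the thioester is the latent C5 aldehyde.

Step 4
Reactants: 4 (S)-2-{4-[2-(benzylsulfanyl)-2-oxoethyl]-5-oxo-1,3-dioxolan-4-yl}acetic acid
Product: 6 S-benzyl 2-[(S)-4-(3-diazo-2-oxopropyl)-5-oxo-1,3-dioxolan-4-yl]ethanethioate, via acid chloride 5 (not isolated)
Conditions: (COCl)2, cat. DMF, CH2Cl2, 0 °C to rt, evaporate; TMSCHN2 (2 equiv), THF/MeCN, 0 °C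
Reagents that add atoms: trimethylsilyldiazomethane, C[Si](C)(C)C=[N+]=[N-]; oxalyl chloride, O=C(Cl)C(Cl)=O (supplies only the chlorine of the unisolated 5)
Why: Arndt–Eistert-type diazoketone synthesis with the non-explosive diazomethane surrogate: the acid chloride acylates the diazo carbon and chloride removes the silyl group. Thioester and dioxolanone are inert and the stereocentre is not touched.

Step 5
Reactants: 6 S-benzyl 2-[(S)-4-(3-diazo-2-oxopropyl)-5-oxo-1,3-dioxolan-4-yl]ethanethioate; 7 4-methoxybenzyl alcohol
Product: 8 S-benzyl 2-[(S)-4-{3-[(4-methoxybenzyl)oxy]-2-oxopropyl}-5-oxo-1,3-dioxolan-4-yl]ethanethioate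
Conditions: 7 (3 equiv), Rh2(OAc)4 (1 mol%), CH2Cl2, rt, slow addition of 6
Reagents that add atoms: none
Why: Dirhodium-carbenoid O–H insertion into the alcohol gives the α-alkoxy ketone; excess alcohol and slow addition of the diazoketone favour intermolecular insertion over intramolecular carbenoid pathways.

Step 6
Reactants: 8 S-benzyl 2-[(S)-4-{3-[(4-methoxybenzyl)oxy]-2-oxopropyl}-5-oxo-1,3-dioxolan-4-yl]ethanethioate
Product: 9 (R)-5-{3-[(4-methoxybenzyl)oxy]-2-oxopropyl}-5-(2-oxoethyl)-1,3-dioxolan-4-one
Conditions: Et3SiH (3 equiv), 10% Pd/C, acetone, rt; filter, use at once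
Reagents that add atoms: none
Why: Fukuyama reduction: zerovalent palladium inserts into the C–S bond and the silane delivers hydride, giving the aldehyde without touching ketone, benzylic ether or lactone. Neutral conditions avoid β-elimination at C1.

Step 7
Reactants: 9 (R)-5-{3-[(4-methoxybenzyl)oxy]-2-oxopropyl}-5-(2-oxoethyl)-1,3-dioxolan-4-one
Product: 10 (5R,8S,9R)-9-hydroxy-8-[(4-methoxybenzyl)oxy]-1,3-dioxaspiro[4.5]decane-4,7-dione (4-O-(4-methoxybenzyl)-3-dehydroquinic acid 1,7-methylene dioxolanone)
Conditions: (S)-proline (20 mol%), DMSO, rt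
Reagents that add atoms: none
Why: (S)-Proline condenses with the C3 ketone, the enamine forms toward C4 (the carbon bearing the ether oxygen, less hindered than the neopentyl C2), the catalyst's carboxylic acid hydrogen-bonds the C5 aldehyde, C4 adds to it, and iminium hydrolysis releases 10. The closest known reaction types are the proline-catalysed 6-enolendo aldol cyclisation of the Hajos–Parrish kind and proline aldols of α-oxygenated ketones. The ring closes in the 6-(enolendo)-exo-trig mode, with the enamine C3=C4 inside the new ring and C5=O outside it. C5 is set by the catalyst: the (E)-enamine is attacked on the face carrying the acid, the tether holds C6 gauche to C3, and the hydrogen-bonded oxygen therefore ends trans to O4 and, for the (S)-catalyst, on the face of the C1 carboxyl carbon (5R). C4 is set in the same event (4S), stays epimerisable next to the ketone and should settle equatorial, trans to O5. C1 is untouched, and because the wanted chair has O4, O5 and the carboxyl carbon all equatorial, any retro-aldol or C4 equilibration under the amine works toward the same isomer. The step needs regioselection, which the substrate secures because closure from C2 or from the aldehyde enamine carbon C6 would give a four-membered ring. It must also outrun β-elimination of the C1 oxygen, for which the mild amine–acid conditions and the poor leaving-group ability of an acetal oxygen are relied on.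

Step 8
Reactants: 10 4-O-(4-methoxybenzyl)-3-dehydroquinic acid 1,7-methylene dioxolanone
Product: 11 (5R,8S,9R)-9-[(tert-butyldimethylsilyl)oxy]-8-[(4-methoxybenzyl)oxy]-1,3-dioxaspiro[4.5]decane-4,7-dione (the 5-O-silyl ether of 10)
Conditions: TBSOTf, 2,6-lutidine, CH2Cl2, −78 °C
Reagents that add atoms: tert-butyldimethylsilyl trifluoromethanesulfonate, CC(C)(C)[Si](C)(C)OS(=O)(=O)C(F)(F)F
Why: Silylation of the secondary C5 alcohol with a silyl triflate and a hindered base at low temperature avoids enolisation and dehydration of the β-hydroxy ketone; blocking O5 directs later acylations to O3 and O4 and prevents lactonisation onto C7.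

Step 9
Reactants: 11 the 5-O-silyl ether of 10
Product: 12 4-O-(4-methoxybenzyl)-5-O-(tert-butyldimethylsilyl)quinic acid 1,7-methylene dioxolanone (3-OH axial, cis to O4)
Conditions: LiBH(s-Bu)3 (1.1 equiv), THF, −78 °C; AcOH quench at −78 °C
Reagents that add atoms: none
Why: Bulky trialkylborohydride reduction of a chair cyclohexanone: hydride arrives from the equatorial direction (axial approach is further blocked by the axial C1 oxygen), giving the axial (3R) alcohol. Low temperature spares the lactone.

Step 10
Reactants: 13 caffeic acid
Product: 15 (E)-3-[3,4-bis(tert-butyldimethylsilyloxy)phenyl]prop-2-enoic acid, via tris-silyl compound 14 (not isolated)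
Conditions: TBSCl (3.5 equiv), imidazole, DMF, rt; then AcOH/THF/H2O, rt
Reagents that add atoms: tert-butyl(chloro)dimethylsilane, CC(C)(C)[Si](C)(C)Cl
Why: Persilylation followed by selective hydrolysis of the silyl ester, which is far more labile than the aryl silyl ethers; the (E)-alkene is unchanged.

Step 11
Reactants: 12 4-O-(4-methoxybenzyl)-5-O-(tert-butyldimethylsilyl)quinic acid 1,7-methylene dioxolanone; 15 (E)-3-[3,4-bis(tert-butyldimethylsilyloxy)phenyl]prop-2-enoic acid
Product: 17 3-O-[(E)-3,4-bis(tert-butyldimethylsilyloxy)cinnamoyl]-4-O-(4-methoxybenzyl)-5-O-(tert-butyldimethylsilyl)quinic acid 1,7-methylene dioxolanone, via acid chloride 16 (not isolated)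
Conditions: 15, (COCl)2, cat. DMF, CH2Cl2, 0 °C to rt, evaporate; then 12, pyridine, DMAP, CH2Cl2, 0 °C to rt
Reagents that add atoms: oxalyl chloride, O=C(Cl)C(Cl)=O (supplies only the chlorine of the unisolated 16)
Why: DMAP-catalysed acylation of the axial alcohol by the acid chloride through the N-acylpyridinium ion; O3 is the only free hydroxyl, so the site is unambiguous.

Step 12
Reactants: 17 the 3-O-acyl 4-O-(4-methoxybenzyl) compound
Product: 18 3-O-[(E)-3,4-bis(tert-butyldimethylsilyloxy)cinnamoyl]-5-O-(tert-butyldimethylsilyl)quinic acid 1,7-methylene dioxolanone (4-OH free)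
Conditions: DDQ (1.5 equiv), CH2Cl2/pH 7 buffer (10:1), 0 °C to rt
Reagents that add atoms: none
Why: Oxidative cleavage of the 4-methoxybenzyl ether: the quinone abstracts benzylic hydride and the oxocarbenium ion is hydrolysed. Silyl ethers, esters and lactone are inert, and the neutral buffer gives the O3 ester no base to migrate.

Step 13
Reactants: 19 p-coumaric acid
Product: 21 (E)-3-[4-(tert-butyldimethylsilyloxy)phenyl]prop-2-enoic acid, via bis-silyl compound 20 (not isolated)
Conditions: TBSCl (2.5 equiv), imidazole, DMF, rt; then AcOH/THF/H2O, rt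
Reagents that add atoms: tert-butyl(chloro)dimethylsilane, CC(C)(C)[Si](C)(C)Cl
Why: Same persilylation and selective silyl ester hydrolysis as in step 10.

Step 14
Reactants: 18 the 4-hydroxy compound; 21 (E)-3-[4-(tert-butyldimethylsilyloxy)phenyl]prop-2-enoic acid
Product: 23 3-O-[(E)-3,4-bis(tert-butyldimethylsilyloxy)cinnamoyl]-4-O-[(E)-4-(tert-butyldimethylsilyloxy)cinnamoyl]-5-O-(tert-butyldimethylsilyl)quinic acid 1,7-methylene dioxolanone, via acid chloride 22 (not isolated)
Conditions: 21, (COCl)2, cat. DMF, CH2Cl2, 0 °C to rt, evaporate; then 18, pyridine, DMAP, CH2Cl2, rt to 35 °C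
Reagents that add atoms: oxalyl chloride, O=C(Cl)C(Cl)=O (supplies only the chlorine of the unisolated 22)
Why: DMAP-catalysed acylation of the equatorial C4 alcohol; the fast acyl transfer from a preformed acid chloride is relied on to outpace base-induced O3-to-O4 migration.

Step 15
Reactants: 23 the fully protected diester
Product: 24 3-O-[(E)-3,4-bis(tert-butyldimethylsilyloxy)cinnamoyl]-4-O-[(E)-4-(tert-butyldimethylsilyloxy)cinnamoyl]-5-O-(tert-butyldimethylsilyl)quinic acid (free 1-OH and CO2H)
Conditions: LiOH (1.3 equiv), THF/H2O (4:1), 0 °C; 1 M HCl to pH 3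
Reagents that add atoms: water (delivered as aqueous LiOH), O
Why: Saponification of the acylal-type lactone: hydroxide adds to the activated C7 carbonyl and the released hemiacetal loses formaldehyde. This carbonyl is far more electrophilic than the two hindered cinnamates, and with O5 still silylated neither acyl migration to O5 nor lactonisation can occur; partial loss of an aryl silyl ether here would not matter for the next step.

Step 16
Reactants: 24 the tetrasilylated acid
Product: 25 3-O-caffeoyl-4-O-p-coumaroylquinic acid (target, CNP0077575.1)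
Conditions: TBAF (6 equiv), AcOH (6 equiv), THF, 0 °C to rt, dark; C18 chromatography (H2O/MeCN, 0.1% HCO2H)
Reagents that add atoms: none
Why: Fluoride cleaves the one alkyl and three aryl silyl ethers; acetic acid buffering keeps the medium non-basic, so the C4 ester should not migrate to the freed O5, and no stereocentre is touched.

## Compound list

1 | citric acid | OC(=O)CC(O)(CC(=O)O)C(=O)O | starting material
2 | 2,2'-(5-oxo-1,3-dioxolane-4,4-diyl)diacetic acid | OC(=O)CC1(CC(=O)O)OCOC1=O | intermediate
3 | 1,3,8-trioxaspiro[4.5]decane-4,7,9-trione | O=C1CC2(CC(=O)O1)OCOC2=O | intermediate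
4 | (S)-2-{4-[2-(benzylsulfanyl)-2-oxoethyl]-5-oxo-1,3-dioxolan-4-yl}acetic acid | O=C(SCc1ccccc1)C[C@@]1(OCOC1=O)CC(=O)O | intermediate
5 | S-benzyl 2-[(R)-4-(2-chloro-2-oxoethyl)-5-oxo-1,3-dioxolan-4-yl]ethanethioate | O=C(SCc1ccccc1)C[C@@]1(OCOC1=O)CC(=O)Cl | intermediate
6 | S-benzyl 2-[(S)-4-(3-diazo-2-oxopropyl)-5-oxo-1,3-dioxolan-4-yl]ethanethioate | O=C(SCc1ccccc1)C[C@@]1(OCOC1=O)CC(=O)C=[N+]=[N-] | intermediate
7 | 4-methoxybenzyl alcohol | COc1ccc(CO)cc1 | starting material
8 | S-benzyl 2-[(S)-4-{3-[(4-methoxybenzyl)oxy]-2-oxopropyl}-5-oxo-1,3-dioxolan-4-yl]ethanethioate | O=C(SCc1ccccc1)C[C@@]1(OCOC1=O)CC(=O)COCc1ccc(OC)cc1 | intermediate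
9 | (R)-5-{3-[(4-methoxybenzyl)oxy]-2-oxopropyl}-5-(2-oxoethyl)-1,3-dioxolan-4-one | O=CC[C@@]1(OCOC1=O)CC(=O)COCc2ccc(OC)cc2 | intermediate
10 | (5R,8S,9R)-9-hydroxy-8-[(4-methoxybenzyl)oxy]-1,3-dioxaspiro[4.5]decane-4,7-dione | COc1ccc(CO[C@H]2[C@H](O)C[C@@]3(OCOC3=O)CC2=O)cc1 | intermediate
11 | (5R,8S,9R)-9-[(tert-butyldimethylsilyl)oxy]-8-[(4-methoxybenzyl)oxy]-1,3-dioxaspiro[4.5]decane-4,7-dione | COc1ccc(CO[C@H]2[C@H](O[Si](C)(C)C(C)(C)C)C[C@@]3(OCOC3=O)CC2=O)cc1 | intermediate
12 | 4-O-(4-methoxybenzyl)-5-O-(tert-butyldimethylsilyl)quinic acid 1,7-methylene dioxolanone | COc1ccc(CO[C@H]2[C@H](O[Si](C)(C)C(C)(C)C)C[C@@]3(OCOC3=O)C[C@H]2O)cc1 | intermediate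
13 | caffeic acid | O=C(O)/C=C/c1ccc(O)c(O)c1 | starting material
14 | tert-butyldimethylsilyl (E)-3-[3,4-bis(tert-butyldimethylsilyloxy)phenyl]prop-2-enoate | CC(C)(C)[Si](C)(C)OC(=O)/C=C/c1ccc(O[Si](C)(C)C(C)(C)C)c(O[Si](C)(C)C(C)(C)C)c1 | intermediate
15 | (E)-3-[3,4-bis(tert-butyldimethylsilyloxy)phenyl]prop-2-enoic acid | O=C(O)/C=C/c1ccc(O[Si](C)(C)C(C)(C)C)c(O[Si](C)(C)C(C)(C)C)c1 | intermediate
16 | (E)-3-[3,4-bis(tert-butyldimethylsilyloxy)phenyl]prop-2-enoyl chloride | O=C(Cl)/C=C/c1ccc(O[Si](C)(C)C(C)(C)C)c(O[Si](C)(C)C(C)(C)C)c1 | intermediate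
17 | 3-O-[(E)-3,4-bis(tert-butyldimethylsilyloxy)cinnamoyl]-4-O-(4-methoxybenzyl)-5-O-(tert-butyldimethylsilyl)quinic acid 1,7-methylene dioxolanone | COc1ccc(CO[C@H]2[C@H](O[Si](C)(C)C(C)(C)C)C[C@@]3(OCOC3=O)C[C@H]2OC(=O)/C=C/c2ccc(O[Si](C)(C)C(C)(C)C)c(O[Si](C)(C)C(C)(C)C)c2)cc1 | intermediate
18 | 3-O-[(E)-3,4-bis(tert-butyldimethylsilyloxy)cinnamoyl]-5-O-(tert-butyldimethylsilyl)quinic acid 1,7-methylene dioxolanone | O[C@H]1[C@H](O[Si](C)(C)C(C)(C)C)C[C@@]2(OCOC2=O)C[C@H]1OC(=O)/C=C/c1ccc(O[Si](C)(C)C(C)(C)C)c(O[Si](C)(C)C(C)(C)C)c1 | intermediate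
19 | p-coumaric acid | O=C(O)/C=C/c1ccc(O)cc1 | starting material
20 | tert-butyldimethylsilyl (E)-3-[4-(tert-butyldimethylsilyloxy)phenyl]prop-2-enoate | CC(C)(C)[Si](C)(C)OC(=O)/C=C/c1ccc(O[Si](C)(C)C(C)(C)C)cc1 | intermediate
21 | (E)-3-[4-(tert-butyldimethylsilyloxy)phenyl]prop-2-enoic acid | O=C(O)/C=C/c1ccc(O[Si](C)(C)C(C)(C)C)cc1 | intermediate
22 | (E)-3-[4-(tert-butyldimethylsilyloxy)phenyl]prop-2-enoyl chloride | O=C(Cl)/C=C/c1ccc(O[Si](C)(C)C(C)(C)C)cc1 | intermediate
23 | 3-O-[(E)-3,4-bis(tert-butyldimethylsilyloxy)cinnamoyl]-4-O-[(E)-4-(tert-butyldimethylsilyloxy)cinnamoyl]-5-O-(tert-butyldimethylsilyl)quinic acid 1,7-methylene dioxolanone | O=C(/C=C/c1ccc(O[Si](C)(C)C(C)(C)C)cc1)O[C@H]1[C@H](O[Si](C)(C)C(C)(C)C)C[C@@]2(OCOC2=O)C[C@H]1OC(=O)/C=C/c1ccc(O[Si](C)(C)C(C)(C)C)c(O[Si](C)(C)C(C)(C)C)c1 | intermediate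
24 | 3-O-[(E)-3,4-bis(tert-butyldimethylsilyloxy)cinnamoyl]-4-O-[(E)-4-(tert-butyldimethylsilyloxy)cinnamoyl]-5-O-(tert-butyldimethylsilyl)quinic acid | O=C(/C=C/c1ccc(O[Si](C)(C)C(C)(C)C)cc1)O[C@H]1[C@H](O[Si](C)(C)C(C)(C)C)C[C@](O)(C(=O)O)C[C@H]1OC(=O)/C=C/c1ccc(O[Si](C)(C)C(C)(C)C)c(O[Si](C)(C)C(C)(C)C)c1 | intermediate
25 | 3-O-caffeoyl-4-O-p-coumaroylquinic acid | O=C(/C=C/c1ccc(O)cc1)O[C@H]1[C@H](O)C[C@](O)(C(=O)O)C[C@H]1OC(=O)/C=C/c1ccc(O)c(O)c1 | target

## Step count and least certain steps

Total step count: 16. Longest linear sequence: 14 steps (steps 1–9, 11, 12, 14, 15, 16, from 1).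

Step 7 (key step).
- What may go wrong: β-elimination of the C1 oxygen through the aldehyde-derived enamine or the C2 enamine, which opens the dioxolanone and loses formaldehyde. The secondary amine may also be acylated by the activated lactone. Control of the aldehyde face may be incomplete; the two trans-diequatorial chairs differ only by the small preference for the carboxyl carbon over oxygen in the equatorial position.
- Fallback (from 8, back to 10): soft enolisation of the ketone of 8 (TMSOTf, Et3N, CH2Cl2, −78 °C) toward the oxygenated side would give S-benzyl 2-[(S)-4-{(Z)-3-[(4-methoxybenzyl)oxy]-2-(trimethylsilyloxy)prop-2-en-1-yl}-5-oxo-1,3-dioxolan-4-yl]ethanethioate F1. Fukuyama reduction (Et3SiH, Pd/C, acetone) would give (S)-5-{(Z)-3-[(4-methoxybenzyl)oxy]-2-(trimethylsilyloxy)prop-2-en-1-yl}-5-(2-oxoethyl)-1,3-dioxolan-4-one F2. An intramolecular Mukaiyama aldol (BF3·OEt2, CH2Cl2, −78 °C, aqueous work-up) under chair substrate control would then rejoin the route at 10; C4 can be equilibrated afterwards.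

Step 3.
- What may go wrong: poor discrimination of the enantiotopic carbonyls, because the two substituents at the spiro carbon (ring O and ring C=O) are similar in size, or the opposite sense of induction.
- Fallback (from 3, back to 4): non-selective thiolysis (BnSH, cat. Et3N) would give racemic 2-{4-[2-(benzylsulfanyl)-2-oxoethyl]-5-oxo-1,3-dioxolan-4-yl}acetic acid F3. Crystallisation of its salt with (R)-1-phenylethylamine should give the (R)-1-phenylethylammonium salt of the (S)-acid F4, and acidification returns 4. Which enantiomer of the amine pairs with the (S)-acid must be determined.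

Step 5.
- What may go wrong: diversion of the rhodium carbenoid into intramolecular carbonyl-ylide formation with the lactone or thioester carbonyl, or into Wolff rearrangement, instead of O–H insertion.
- Fallback (from 4 through 5, back to 8): 7 would be converted (NaH, (iodomethyl)tributylstannane, THF) into tributyl{[(4-methoxybenzyl)oxy]methyl}stannane F5. A Stille-type ketone synthesis with acid chloride 5 (cat. PdCl2(PPh3)2, THF, 60 °C) would give 8 directly, with no diazo compound.

Step 14.
- What may go wrong: slow acylation of the flanked C4 hydroxyl, allowing base-induced migration of the caffeoyl group from O3 to O4 and scrambling of the ester pattern.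
- Fallback (from 18, back to 23): the small acyl donor diethylphosphonoacetic acid (DIC, cat. DMAP, CH2Cl2) would give the 4-O-(diethoxyphosphorylacetyl) derivative of 18 F6. A Horner–Wadsworth–Emmons olefination with commercial 4-(tert-butyldimethylsilyloxy)benzaldehyde (LiCl, i-Pr2NEt, MeCN) would build the (E)-cinnamate on the ring and rejoin the route at 23.

Step 15.
- What may go wrong: competing hydroxide attack on the cinnamate esters or the aryl silyl ethers, or acyl transfer to the freed O1.
- Fallback (from 23, back to 25): alcoholysis of the lactone with 2-(trimethylsilyl)ethanol (cat. DMAP, 40 °C) would give the 2-(trimethylsilyl)ethyl ester of 24 F7. The buffered fluoride conditions of step 16 would then remove this ester and all four silyl ethers in one operation and give 25.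

## Further compounds

F1 | step 7 | S-benzyl 2-[(S)-4-{(Z)-3-[(4-methoxybenzyl)oxy]-2-(trimethylsilyloxy)prop-2-en-1-yl}-5-oxo-1,3-dioxolan-4-yl]ethanethioate | O=C(SCc1ccccc1)C[C@@]1(OCOC1=O)C/C(O[Si](C)(C)C)=C/OCc1ccc(OC)cc1
F2 | step 7 | (S)-5-{(Z)-3-[(4-methoxybenzyl)oxy]-2-(trimethylsilyloxy)prop-2-en-1-yl}-5-(2-oxoethyl)-1,3-dioxolan-4-one | O=CC[C@@]1(OCOC1=O)C/C(O[Si](C)(C)C)=C/OCc1ccc(OC)cc1
F3 | step 3 | racemic 2-{4-[2-(benzylsulfanyl)-2-oxoethyl]-5-oxo-1,3-dioxolan-4-yl}acetic acid | O=C(SCc1ccccc1)CC1(OCOC1=O)CC(=O)O
F4 | step 3 | (R)-1-phenylethylammonium salt of the (S)-acid 4 | O=C(SCc1ccccc1)C[C@@]1(OCOC1=O)CC(=O)[O-].C[C@@H]([NH3+])c1ccccc1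
F5 | step 5 | tributyl{[(4-methoxybenzyl)oxy]methyl}stannane | CCCC[Sn](CCCC)(CCCC)COCc1ccc(OC)cc1
F6 | step 14 | 3-O-[(E)-3,4-bis(tert-butyldimethylsilyloxy)cinnamoyl]-4-O-(diethoxyphosphorylacetyl)-5-O-(tert-butyldimethylsilyl)quinic acid 1,7-methylene dioxolanone | CCOP(=O)(OCC)CC(=O)O[C@H]1[C@H](O[Si](C)(C)C(C)(C)C)C[C@@]2(OCOC2=O)C[C@H]1OC(=O)/C=C/c1ccc(O[Si](C)(C)C(C)(C)C)c(O[Si](C)(C)C(C)(C)C)c1
F7 | step 15 | 2-(trimethylsilyl)ethyl ester of 24 | O=C(/C=C/c1ccc(O[Si](C)(C)C(C)(C)C)cc1)O[C@H]1[C@H](O[Si](C)(C)C(C)(C)C)C[C@](O)(C(=O)OCC[Si](C)(C)C)C[C@H]1OC(=O)/C=C/c1ccc(O[Si](C)(C)C(C)(C)C)c(O[Si](C)(C)C(C)(C)C)c1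
A1 | alternative 1 | 2-(benzoyloxy)acrolein | C=C(OC(=O)c1ccccc1)C=O
A2 | alternative 1 | buta-1,3-diene | C=CC=C
A3 | alternative 1 | (S)-1-formylcyclohex-3-en-1-yl benzoate | C1=CC[C@](OC(=O)c2ccccc2)(C=O)CC1
A4 | alternative 1 | 1-O-benzoylquinic acid 1,5-lactone | O[C@H]1[C@H]2C[C@](OC(=O)c3ccccc3)(C(=O)O2)C[C@H]1O
A5 | alternative 2 | L-malic acid | OC(=O)C[C@H](O)C(=O)O
A6 | alternative 2 | methyl (2S,4R)-2,4-dihydroxy-2-(prop-2-en-1-yl)hex-5-enoate | C=C[C@H](O)C[C@](O)(C(=O)OC)CC=C
A7 | alternative 2 | methyl (1S,5R)-1,5-dihydroxycyclohex-3-ene-1-carboxylate | C1=C[C@H](O)C[C@](O)(C(=O)OC)C1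
A8 | alternative 2 | methyl (−)-quinate | O[C@H]1[C@H](O)C[C@](O)(C(=O)OC)C[C@H]1O
A9 | alternative 3 | diethyl D-tartrate | CCOC(=O)[C@@H](O)[C@H](O)C(=O)OCC
A10 | alternative 3 | ethyl 3-[(4R,5S)-5-acetyl-2,2-dimethyl-1,3-dioxolan-4-yl]-2-oxopropanoate | CC(=O)[C@H]1OC(C)(C)O[C@@H]1CC(=O)C(=O)OCC
A11 | alternative 3 | ethyl 4,5-O-isopropylidene-3-dehydroquinate | CC1(C)O[C@H]2[C@H](O1)C[C@](O)(C(=O)OCC)CC2=O
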